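**Strategy**

The route rests on cutting the bond between C1 (the ring CH that carries the propanoate arm, β to the lactone carbonyl C16) and C2 (the CH2 shared by the δ-lactone and the 14-membered carbocycle). C2 and the oxygen-bearing C3 are read as the two carbons of a vinyl group on the tertiary carbinol C4; C1 as a β-keto ester enol triflate. Enantioselective diboration of the vinyl group gives a 1,2-bis(boronate); in the key step its primary C–B bond closes the carbocycle by Suzuki–Miyaura coupling, and oxidative work-up turns the secondary C–B bond into the C3 oxygen, which lactonises. The precursor is an acyclic, farnesol-derived epoxy triflate.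

Key step: step 13

Remark on numbering: cembrane-type numbering is used throughout. C1 = ring CH bearing the propanoate arm; C2 = lactone CH2; C3 = lactone O–CH; C4 = C(CH3)(OH) (C18 = its methyl); C5, C6; C7 (bears OOH); C8 (bears exocyclic C19); C9, C10; C11 and C12 = epoxide carbons (C20 = methyl on C12); C13, C14; C15 = CH(CH3) of the lactone (C17 = its methyl); C16 = lactone C=O.

Remark on the chemistry (assumption): in step 11 the ligand enantiomer is the one that sends boron to the Re face of C3. The (R,R) ligand is written; its mirror image is used should a model diol show the opposite sense.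

**Route**

Step 1
Reactants: 1 (2E,6E)-farnesol
Product: 2 (2E,6E)-3,7,11-trimethyldodeca-2,6,10-trien-1-yl acetate
Conditions: Ac2O, pyridine, 4-(dimethylamino)pyridine (cat.), CH2Cl2, 0 °C to rt
Reagents that add atoms: acetic anhydride CC(=O)OC(C)=O
Why: Standard O-acylation masks the C2 allylic alcohol so that the first Sharpless epoxidation can later address the C13 alcohol alone; no stereocentre is formed.

Step 2
Reactants: 2 farnesyl acetate
Product: 3 (2E,6E,10E)-12-hydroxy-3,7,11-trimethyldodeca-2,6,10-trien-1-yl acetate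
Conditions: SeO2 (cat.), t-BuOOH, salicylic acid (cat.), CH2Cl2, rt
Reagents that add atoms: tert-butyl hydroperoxide CC(C)(C)OO
Why: Riley allylic oxidation (ene reaction, then [2,3]-shift) should select the (E)-methyl group of the terminal, most electron-rich trisubstituted alkene and give the (10E)-allylic alcohol at C13.

Step 3
Reactants: 3 12-hydroxyfarnesyl acetate
Product: 4 (2E,6E)-9-[(2S,3S)-3-(hydroxymethyl)-3-methyloxiran-2-yl]-3,7-dimethylnona-2,6-dien-1-yl acetate
Conditions: Ti(Oi-Pr)4 (cat.), L-(+)-diethyl tartrate, t-BuOOH, 4 Å molecular sieves, CH2Cl2, −20 °C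
Reagents that add atoms: tert-butyl hydroperoxide CC(C)(C)OO
Why: Sharpless asymmetric epoxidation touches only the alkene that carries the free allylic alcohol, and the L-(+)-tartrate titanium complex delivers oxygen to the face that sets C11 and C12 as (11S,12S) (reagent control).

Step 4
Reactants: 4 epoxy alcohol; 5 methyl (triphenyl-λ5-phosphanylidene)acetate
Product: 7 methyl (2E)-3-[(2S,3S)-3-[(3E,7E)-9-acetoxy-3,7-dimethylnona-3,7-dien-1-yl]-2-methyloxiran-2-yl]prop-2-enoate, via epoxy aldehyde 6 (not isolated)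
Conditions: PhI(OAc)2, 2,2,6,6-tetramethylpiperidin-1-oxyl (cat.), CH2Cl2, rt; then 5, rt
Reagents that add atoms: none
Why: Oxoammonium oxidation gives the non-enolisable epoxy aldehyde, and Wittig olefination with the stabilised ylide in the same flask should give the (E)-enoate, adding C14 and C1.

Step 5
Reactants: 7 epoxy enoate
Product: 8 methyl 3-[(2S,3S)-3-[(3E,7E)-9-acetoxy-3,7-dimethylnona-3,7-dien-1-yl]-2-methyloxiran-2-yl]propanoate
Conditions: 2-nitrobenzenesulfonyl hydrazide, Et3N, CH2Cl2, rt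
Reagents that add atoms: none
Why: Diimide reduction should take the disubstituted conjugated C13=C14 bond much faster than the trisubstituted alkenes and, unlike hydride or hydrogenolysis conditions, leaves the allylic epoxide C–O bond intact.

Step 6
Reactants: 8 acetate ester
Product: 9 methyl 3-[(2S,3S)-3-[(3E,7E)-9-hydroxy-3,7-dimethylnona-3,7-dien-1-yl]-2-methyloxiran-2-yl]propanoate
Conditions: K2CO3, MeOH, 0 °C
Reagents that add atoms: none
Why: Base-catalysed transesterification removes the acetate (the methyl ester exchanges degenerately) and frees the C2 allylic alcohol.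

Step 7
Reactants: 9 allylic alcohol
Product: 10 methyl 3-[(2S,3S)-3-[(3E)-6-[(2S,3S)-3-(hydroxymethyl)-2-methyloxiran-2-yl]-3-methylhex-3-en-1-yl]-2-methyloxiran-2-yl]propanoate
Conditions: Ti(Oi-Pr)4 (cat.), L-(+)-diethyl tartrate, t-BuOOH, 4 Å molecular sieves, CH2Cl2, −20 °C
Reagents that add atoms: tert-butyl hydroperoxide CC(C)(C)OO
Why: A second Sharpless asymmetric epoxidation, again confined to the allylic-alcohol alkene, should give the (3S,4S) epoxide and so fixes C4 (reagent control).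

Step 8
Reactants: 10 bis-epoxy alcohol
Product: 12 methyl 3-[(2S,3S)-3-[(3E,7S)-7-hydroxy-3,7-dimethylnona-3,8-dien-1-yl]-2-methyloxiran-2-yl]propanoate, via epoxy iodide 11 (not isolated)
Conditions: PPh3, I2, imidazole, Et2O/MeCN, 0 °C; then Zn dust, EtOH, 60 °C
Reagents that add atoms: none
Why: Appel-type iodination followed by zinc-induced reductive ring opening (β-elimination of the C3–O bond) transposes the epoxy alcohol into the C2=C3 vinyl carbinol; the C4–O bond is never broken, so C4 stays (S).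

Step 9
Reactants: 12 tertiary allylic alcohol
Product: 13 methyl 3-[(2S,3S)-3-[(3E,7S)-3,7-dimethyl-7-(triethylsilyloxy)nona-3,8-dien-1-yl]-2-methyloxiran-2-yl]propanoate
Conditions: Et3SiOTf, 2,6-lutidine, CH2Cl2, −78 to 0 °C
Reagents that add atoms: triethylsilyl trifluoromethanesulfonate CC[Si](CC)(CC)OS(=O)(=O)C(F)(F)F
Why: Silyl triflate silylation protects the hindered tertiary alcohol against the base, boron and palladium chemistry that follows.

Step 10
Reactants: 13 silyl ether methyl ester; 14 methyl propanoate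
Product: 15 methyl 5-[(2S,3S)-3-[(3E,7S)-3,7-dimethyl-7-(triethylsilyloxy)nona-3,8-dien-1-yl]-2-methyloxiran-2-yl]-2-methyl-3-oxopentanoate (C15 epimers)
Conditions: LiN(i-Pr)2, 14 (3 equiv), THF, −78 °C; then 13, −78 to −20 °C
Reagents that add atoms: none
Why: Crossed Claisen condensation of the preformed lithium enolate of methyl propanoate on the methyl ester installs C15, C16 and C17; C15 is configurationally labile and is left unset.

Step 11
Reactants: 15 β-keto ester
Product: 16 methyl 5-[(2S,3S)-3-[(3E,7S,8R)-3,7-dimethyl-8,9-bis(4,4,5,5-tetramethyl-1,3,2-dioxaborolan-2-yl)-7-(triethylsilyloxy)non-3-en-1-yl]-2-methyloxiran-2-yl]-2-methyl-3-oxopentanoate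
Conditions: Pt(dba)3 (cat.), (R,R)-α,α,α′,α′-tetrakis(3,5-diethylphenyl)-2,2-dimethyl-1,3-dioxolane-4,5-dimethanol phenylphosphonite (cat.), B2(pin)2, THF, 60 °C
Reagents that add atoms: bis(pinacolato)diboron CC1(C)OB(OC1(C)C)B1OC(C)(C)C(C)(C)O1
Why: Platinum-catalysed enantioselective syn-diboration is specific for the monosubstituted alkene, and the chiral phosphonite ligand should direct both boron atoms to the Re face of C3, setting C3 under reagent control.

Step 12
Reactants: 16 bis(boronate) β-keto ester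
Product: 17 methyl (2Z)-5-[(2S,3S)-3-[(3E,7S,8R)-3,7-dimethyl-8,9-bis(4,4,5,5-tetramethyl-1,3,2-dioxaborolan-2-yl)-7-(triethylsilyloxy)non-3-en-1-yl]-2-methyloxiran-2-yl]-2-methyl-3-(trifluoromethylsulfonyloxy)pent-2-enoate
Conditions: NaH, THF, 0 °C; then PhNTf2, 0 °C to rt
Reagents that add atoms: N-phenylbis(trifluoromethanesulfonimide) O=S(=O)(N(c1ccccc1)S(=O)(=O)C(F)(F)F)C(F)(F)F
Why: O-sulfonylation of the chelated sodium enolate should give the (Z)-enol triflate (triflate cis to the ester), the geometry that later places C2 cis to C16 for lactonisation.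

Step 13
Reactants: 17 bis(boronate) enol triflate
Product: 20 (3R,4S,7E,11S,12S)-11,12-epoxy-4-(triethylsilyloxy)cembra-1(15),7-dien-16,3-olide, via macrocyclic boronate 18 (not isolated), via hydroxy ester 19 (not isolated)
Conditions: Pd(OAc)2 (cat.), 2-dicyclohexylphosphino-2′,6′-diisopropoxybiphenyl (cat.), K3PO4, THF/H2O, 60 °C, slow addition (2 mM final); then 30% H2O2, aq. NaHCO3, 0 °C to rt
Reagents that add atoms: hydrogen peroxide OO
Why: Zerovalent palladium inserts into the C1–OTf bond, the primary C2–B bond transmetalates (activated by the neighbouring C3 boronate, which itself stays a spectator) and reductive elimination forms C1–C2 with retention of alkene geometry; peroxide then converts C3–B into C3–O with retention and the new hydroxyl acylates on the cis-disposed methyl ester. The closest known reaction type is the chemoselective Suzuki–Miyaura coupling of 1,2-bis(boronic esters) with alkenyl triflates, run here intramolecularly in the manner of a B-alkyl Suzuki macrocyclisation. The 14-membered carbocycle closes by C(sp3)–C(sp2) reductive elimination with the C1=C15 alkene left exocyclic to it, and the six-membered lactone closes by 6-exo-trig acyl substitution of O3 on C16. No new stereocentre is formed: C3 (set in step 11) is carried through with retention, and the C1=C15 geometry comes from the (Z)-triflate. The step needs primary-over-secondary C–B selectivity (secured by sterics and the vicinal-boronate effect), cyclisation over oligomerisation (slow addition at high dilution) and survival of the epoxide, the C7=C8 alkene and the silyl ether (mild aqueous base).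

Step 14
Reactants: 20 unsaturated lactone
Product: 22 (1R,3R,4S,7E,11S,12S,15S)-11,12-epoxy-4-(triethylsilyloxy)cembr-7-en-16,3-olide, via 15-epi lactone 21 (not isolated)
Conditions: NiCl2·6H2O (cat.), NaBH4, MeOH/THF, −20 °C; then 1,8-diazabicyclo[5.4.0]undec-7-ene, toluene, 80 °C
Reagents that add atoms: none
Why: Nickel boride conjugate reduction should add hydrogen to the face of the dihydropyranone anti to the C3 substituent, setting C1 cis to C3 (substrate control), and base equilibration then moves the C15 methyl into the equatorial position trans to C14.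

Step 15
Reactants: 22 silyl-protected lactone
Product: 23 (1R,3R,4S,7E,11S,12S,15S)-11,12-epoxy-4-hydroxycembr-7-en-16,3-olide
Conditions: Bu4NF, THF, 0 °C to rt
Reagents that add atoms: none
Why: Fluoride cleaves the tertiary silyl ether without touching the epoxide, the alkene or the lactone.

Step 16
Reactants: 23 hydroxy lactone
Product: 24 (1R,3R,4S,7S,11S,12S,15S)-11,12-epoxy-7-hydroperoxy-4-hydroxycembr-8(19)-en-16,3-olide (CNP0319766.2)
Conditions: O2, 5,10,15,20-tetraphenylporphyrin (cat.), visible light, CH2Cl2, −20 °C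
Reagents that add atoms: dioxygen O=O
Why: Schenck ene reaction of singlet oxygen with the (E)-trisubstituted alkene should place oxygen on C7 with abstraction of a hydrogen from the cis-disposed C19 methyl group (cis effect), and approach from the outer face of the macrocycle is expected to give the (7S) hydroperoxide.

**Compound list**

1 | (2E,6E)-farnesol | OC/C=C(\C)CC/C=C(\C)CCC=C(C)C | starting material
2 | (2E,6E)-3,7,11-trimethyldodeca-2,6,10-trien-1-yl acetate | CC(=O)OC/C=C(\C)CC/C=C(\C)CCC=C(C)C | intermediate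
3 | (2E,6E,10E)-12-hydroxy-3,7,11-trimethyldodeca-2,6,10-trien-1-yl acetate | CC(=O)OC/C=C(\C)CC/C=C(\C)CC/C=C(\C)CO | intermediate
4 | (2E,6E)-9-[(2S,3S)-3-(hydroxymethyl)-3-methyloxiran-2-yl]-3,7-dimethylnona-2,6-dien-1-yl acetate | CC(=O)OC/C=C(\C)CC/C=C(\C)CC[C@@H]1O[C@@]1(C)CO | intermediate
5 | methyl (triphenyl-λ5-phosphanylidene)acetate | COC(=O)C=P(c1ccccc1)(c1ccccc1)c1ccccc1 | starting material
6 | (2E,6E)-9-[(2S,3R)-3-formyl-3-methyloxiran-2-yl]-3,7-dimethylnona-2,6-dien-1-yl acetate | CC(=O)OC/C=C(\C)CC/C=C(\C)CC[C@@H]1O[C@@]1(C)C=O | intermediate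
7 | methyl (2E)-3-[(2S,3S)-3-[(3E,7E)-9-acetoxy-3,7-dimethylnona-3,7-dien-1-yl]-2-methyloxiran-2-yl]prop-2-enoate | CC(=O)OC/C=C(\C)CC/C=C(\C)CC[C@@H]1O[C@@]1(C)/C=C/C(=O)OC | intermediate
8 | methyl 3-[(2S,3S)-3-[(3E,7E)-9-acetoxy-3,7-dimethylnona-3,7-dien-1-yl]-2-methyloxiran-2-yl]propanoate | CC(=O)OC/C=C(\C)CC/C=C(\C)CC[C@@H]1O[C@@]1(C)CCC(=O)OC | intermediate
9 | methyl 3-[(2S,3S)-3-[(3E,7E)-9-hydroxy-3,7-dimethylnona-3,7-dien-1-yl]-2-methyloxiran-2-yl]propanoate | OC/C=C(\C)CC/C=C(\C)CC[C@@H]1O[C@@]1(C)CCC(=O)OC | intermediate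
10 | methyl 3-[(2S,3S)-3-[(3E)-6-[(2S,3S)-3-(hydroxymethyl)-2-methyloxiran-2-yl]-3-methylhex-3-en-1-yl]-2-methyloxiran-2-yl]propanoate | OC[C@@H]1O[C@@]1(C)CC/C=C(\C)CC[C@@H]2O[C@@]2(C)CCC(=O)OC | intermediate
11 | methyl 3-[(2S,3S)-3-[(3E)-6-[(2S,3R)-3-(iodomethyl)-2-methyloxiran-2-yl]-3-methylhex-3-en-1-yl]-2-methyloxiran-2-yl]propanoate | IC[C@@H]1O[C@@]1(C)CC/C=C(\C)CC[C@@H]2O[C@@]2(C)CCC(=O)OC | intermediate
12 | methyl 3-[(2S,3S)-3-[(3E,7S)-7-hydroxy-3,7-dimethylnona-3,8-dien-1-yl]-2-methyloxiran-2-yl]propanoate | C=C[C@@](C)(O)CC/C=C(\C)CC[C@@H]1O[C@@]1(C)CCC(=O)OC | intermediate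
13 | methyl 3-[(2S,3S)-3-[(3E,7S)-3,7-dimethyl-7-(triethylsilyloxy)nona-3,8-dien-1-yl]-2-methyloxiran-2-yl]propanoate | C=C[C@@](C)(O[Si](CC)(CC)CC)CC/C=C(\C)CC[C@@H]1O[C@@]1(C)CCC(=O)OC | intermediate
14 | methyl propanoate | CCC(=O)OC | starting material
15 | methyl 5-[(2S,3S)-3-[(3E,7S)-3,7-dimethyl-7-(triethylsilyloxy)nona-3,8-dien-1-yl]-2-methyloxiran-2-yl]-2-methyl-3-oxopentanoate (C15 epimers) | C=C[C@@](C)(O[Si](CC)(CC)CC)CC/C=C(\C)CC[C@@H]1O[C@@]1(C)CCC(=O)C(C)C(=O)OC | intermediate
16 | methyl 5-[(2S,3S)-3-[(3E,7S,8R)-3,7-dimethyl-8,9-bis(4,4,5,5-tetramethyl-1,3,2-dioxaborolan-2-yl)-7-(triethylsilyloxy)non-3-en-1-yl]-2-methyloxiran-2-yl]-2-methyl-3-oxopentanoate | CC1(C)OB(OC1(C)C)C[C@@H](B1OC(C)(C)C(C)(C)O1)[C@@](C)(O[Si](CC)(CC)CC)CC/C=C(\C)CC[C@@H]1O[C@@]1(C)CCC(=O)C(C)C(=O)OC | intermediate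
17 | methyl (2Z)-5-[(2S,3S)-3-[(3E,7S,8R)-3,7-dimethyl-8,9-bis(4,4,5,5-tetramethyl-1,3,2-dioxaborolan-2-yl)-7-(triethylsilyloxy)non-3-en-1-yl]-2-methyloxiran-2-yl]-2-methyl-3-(trifluoromethylsulfonyloxy)pent-2-enoate | CC1(C)OB(OC1(C)C)C[C@@H](B1OC(C)(C)C(C)(C)O1)[C@@](C)(O[Si](CC)(CC)CC)CC/C=C(\C)CC[C@@H]1O[C@@]1(C)CC/C(OS(=O)(=O)C(F)(F)F)=C(\C)C(=O)OC | intermediate
18 | methyl (1(15)Z,3R,4S,7E,11S,12S)-11,12-epoxy-3-(4,4,5,5-tetramethyl-1,3,2-dioxaborolan-2-yl)-4-(triethylsilyloxy)cembra-1(15),7-dien-16-oate | COC(=O)/C(C)=C1\C[C@@H](B2OC(C)(C)C(C)(C)O2)[C@@](C)(O[Si](CC)(CC)CC)CC/C=C(\C)CC[C@@H]2O[C@@]2(C)CC1 | intermediate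
19 | methyl (1(15)Z,3R,4S,7E,11S,12S)-11,12-epoxy-3-hydroxy-4-(triethylsilyloxy)cembra-1(15),7-dien-16-oate | COC(=O)/C(C)=C1\C[C@@H](O)[C@@](C)(O[Si](CC)(CC)CC)CC/C=C(\C)CC[C@@H]2O[C@@]2(C)CC1 | intermediate
20 | (3R,4S,7E,11S,12S)-11,12-epoxy-4-(triethylsilyloxy)cembra-1(15),7-dien-16,3-olide | CC1=C2C[C@@H](OC1=O)[C@@](C)(O[Si](CC)(CC)CC)CC/C=C(\C)CC[C@@H]1O[C@@]1(C)CC2 | intermediate
21 | (1R,3R,4S,7E,11S,12S,15R)-11,12-epoxy-4-(triethylsilyloxy)cembr-7-en-16,3-olide (15-epimer) | C1C[C@@H]2O[C@@]2(C)CC[C@@H]2C[C@@H](OC(=O)[C@@H]2C)[C@@](C)(O[Si](CC)(CC)CC)CC/C=C1\C | intermediate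
22 | (1R,3R,4S,7E,11S,12S,15S)-11,12-epoxy-4-(triethylsilyloxy)cembr-7-en-16,3-olide | C1C[C@@H]2O[C@@]2(C)CC[C@@H]2C[C@@H](OC(=O)[C@H]2C)[C@@](C)(O[Si](CC)(CC)CC)CC/C=C1\C | intermediate
23 | (1R,3R,4S,7E,11S,12S,15S)-11,12-epoxy-4-hydroxycembr-7-en-16,3-olide | C1C[C@@H]2O[C@@]2(C)CC[C@@H]2C[C@@H](OC(=O)[C@H]2C)[C@@](C)(O)CC/C=C1\C | intermediate
24 | (1R,3R,4S,7S,11S,12S,15S)-11,12-epoxy-7-hydroperoxy-4-hydroxycembr-8(19)-en-16,3-olide (CNP0319766.2) | C=C1CC[C@@H]2O[C@@]2(C)CC[C@@H]2C[C@@H](OC(=O)[C@H]2C)[C@@](C)(O)CC[C@@H]1OO | target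

**Summary**

Total step count: 16. Longest linear sequence: 16 steps (1 to 24).

Steps most likely to fail:

1. Step 13 (key step). At the dilution needed for ring closure, transmetalation of the pinacol boronate may be too slow, so that protodeboronation, β-hydride elimination, triflate hydrolysis or oligomerisation outrun cyclisation. The fallback closes the same C1–C2 bond by a dipolar cycloaddition and sets out from 13. i-Bu2AlH (CH2Cl2, −78 °C) should give the aldehyde F1, and NH2OH·HCl with pyridine the oxime F2. Aqueous NaOCl in CH2Cl2 under high dilution generates the nitrile oxide F3, whose intramolecular 1,3-dipolar cycloaddition onto the vinyl group joins C1 to C2 and O to C3 in the bridged isoxazoline F4. Here C3 is set only under substrate control by the allylic C4 silyl ether, so epimers may need separating. Mo(CO)6 in wet MeCN cleaves the N–O bond to the β-hydroxy ketone F5. Esterification of the C3 hydroxyl with 2-(diethoxyphosphoryl)propanoic acid (N,N′-dicyclohexylcarbodiimide, 4-(dimethylamino)pyridine) gives the phosphonate ester F6. Intramolecular Horner–Wadsworth–Emmons olefination (LiCl, 1,8-diazabicyclo[5.4.0]undec-7-ene, MeCN) closes the lactone and comes back to the route at 20.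

2. Step 16. Oxygen transfer may show poor facial selectivity at C7 and incomplete regioselectivity (hydrogen abstraction from C6 gives the tertiary C8 hydroperoxide instead). The fallback sets C7 by reagent control and sets out from 23. Photooxygenation as in step 16, followed in the same flask by Ac2O, pyridine and 4-(dimethylamino)pyridine, dehydrates both secondary hydroperoxides (24 and its 7-epimer F7) by Kornblum–DeLaMare elimination to the enone F8. The tertiary regioisomer cannot dehydrate and is removed. Corey–Bakshi–Shibata reduction ((S)-1-methyl-3,3-diphenyltetrahydro-1H,3H-pyrrolo[1,2-c][1,3,2]oxazaborole, BH3·SMe2, −30 °C) should give the (7R)-allylic alcohol F9. Mesylation (MsCl, Et3N, −40 °C) gives the mesylate F10. Displacement with 2-methoxypropan-2-yl hydroperoxide (CsOH, DMF, 0 °C, inversion) gives the peroxyketal F11, which aqueous AcOH unmasks to come back at 24.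

3. Step 14. Hydride delivery to the tetrasubstituted C1=C15 bond may be sluggish, may show poor facial selectivity at C1, or may compete with reduction of the lactone carbonyl. The fallback sets out from 20 and replaces hydride delivery by single-electron reduction with SmI2 (N,N-dimethylacetamide, t-BuOH, THF, rt). The radical anion is protonated at C1 along the axial trajectory, which places C14 equatorial and cis to C4, and the resulting enolate is protonated at C15. The same base equilibration as in step 14 then comes back to the route at 22; no new compound arises.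

Further compounds
F1 | step 13 | 3-[(2S,3S)-3-[(3E,7S)-3,7-dimethyl-7-(triethylsilyloxy)nona-3,8-dien-1-yl]-2-methyloxiran-2-yl]propanal | C=C[C@@](C)(O[Si](CC)(CC)CC)CC/C=C(\C)CC[C@@H]1O[C@@]1(C)CCC=O
F2 | step 13 | oxime of F1 | C=C[C@@](C)(O[Si](CC)(CC)CC)CC/C=C(\C)CC[C@@H]1O[C@@]1(C)CCC=NO
F3 | step 13 | nitrile oxide from F2 | C=C[C@@](C)(O[Si](CC)(CC)CC)CC/C=C(\C)CC[C@@H]1O[C@@]1(C)CCC#[N+][O-]
F4 | step 13 | (3R,4S,7E,11S,12S)-bridged isoxazoline (C1=N–O–C3 with C2 as ring CH2; 11,12-epoxide; 4-triethylsilyloxy) | C1C[C@@H]2O[C@@]2(C)CCC2=NO[C@H](C2)[C@@](C)(O[Si](CC)(CC)CC)CC/C=C1\C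
F5 | step 13 | (3R,4S,7E,11S,12S)-11,12-epoxy-3-hydroxy-4,8,12-trimethyl-4-(triethylsilyloxy)cyclotetradec-7-en-1-one (cembrane numbering) | C1C[C@@H]2O[C@@]2(C)CCC(=O)C[C@@H](O)[C@@](C)(O[Si](CC)(CC)CC)CC/C=C1\C
F6 | step 13 | 2-(diethoxyphosphoryl)propanoate ester of F5 at O3 | C1C[C@@H]2O[C@@]2(C)CCC(=O)C[C@@H](OC(=O)C(C)P(=O)(OCC)OCC)[C@@](C)(O[Si](CC)(CC)CC)CC/C=C1\C
F7 | step 16 | (7R)-epimer of 24 | C=C1CC[C@@H]2O[C@@]2(C)CC[C@@H]2C[C@@H](OC(=O)[C@H]2C)[C@@](C)(O)CC[C@H]1OO
F8 | step 16 | (1R,3R,4S,11S,12S,15S)-11,12-epoxy-4-hydroxy-7-oxocembr-8(19)-en-16,3-olide | C=C1CC[C@@H]2O[C@@]2(C)CC[C@@H]2C[C@@H](OC(=O)[C@H]2C)[C@@](C)(O)CCC1=O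
F9 | step 16 | (1R,3R,4S,7R,11S,12S,15S)-11,12-epoxy-4,7-dihydroxycembr-8(19)-en-16,3-olide | C=C1CC[C@@H]2O[C@@]2(C)CC[C@@H]2C[C@@H](OC(=O)[C@H]2C)[C@@](C)(O)CC[C@H]1O
F10 | step 16 | (7R)-7-methanesulfonate of F9 | C=C1CC[C@@H]2O[C@@]2(C)CC[C@@H]2C[C@@H](OC(=O)[C@H]2C)[C@@](C)(O)CC[C@H]1OS(C)(=O)=O
F11 | step 16 | (7S)-7-(2-methoxypropan-2-ylperoxy) derivative (peroxyketal of 24) | C=C1CC[C@@H]2O[C@@]2(C)CC[C@@H]2C[C@@H](OC(=O)[C@H]2C)[C@@](C)(O)CC[C@@H]1OOC(C)(C)OC
F0 | step 14 | none | none
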